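## Retrosynthetic overview

1. The target comes from acid unmasking (C14 acetal, C15 silyl ether) of macrocycle 28, whose ten-membered ring is closed last by ring-closing metathesis at C4=C5 of the bis-angelate seco-diene 27.
2. The C9–C10 bond is the late union of two C8 halves: chelation-controlled addition of the alkenylmagnesium from (Z)-iodide 9 (C1–C4, C10, C14, C15) to α-PMB-oxy aldehyde 20 (C5–C9, C11–C13), which sets C9.
3. Aldehyde 20 comes from Zn-Barbier allylation of acrolein with bromomethyl-dihydropyranone 15 (sets C6 and C7 from C8), then δ→γ translactonisation; 15 comes from (S)-but-3-ene-1,2-diol and 2-(bromomethyl)acrylic acid by metathesis.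
4. Iodide 9 comes from 2-methylidenepropane-1,3-diol, allylmagnesium bromide and crotonaldehyde (allyl–allyl coupling, cross-metathesis, α-iodination, acetalisation).
5. Ring order: dihydropyranone (temporary) → α-methylene-γ-butyrolactone → ten-membered carbocycle.

Assumption: atom labels C1–C15 follow germacrane numbering (lactone C6–O–C12, exo-methylene C13, esters on C8 and C9, CHO = C14, CH2OH = C15); compounds 1, 4, 6, 10, 13, 16 and 25 are taken as purchasable.

## Route

Step 1
Reactants: 1 2-methylidenepropane-1,3-diol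
Product: 2 2-({[tert-butyl(dimethyl)silyl]oxy}methyl)prop-2-en-1-ol
Conditions: TBSCl (1.0 equiv), imidazole, 1 (3 equiv), THF, 0 °C → rt
Reagents that add atoms: tert-butyl(chloro)dimethylsilane, CC(C)(C)[Si](C)(C)Cl
Why: Statistical mono-silylation of one of two equivalent primary hydroxyls (excess diol suppresses the bis-ether), with no stereocentre involved.

Step 2
Reactants: 2 2-({[tert-butyl(dimethyl)silyl]oxy}methyl)prop-2-en-1-ol
Product: 3 {[2-(bromomethyl)prop-2-en-1-yl]oxy}(tert-butyl)dimethylsilane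
Conditions: CBr4, PPh3, CH2Cl2, 0 °C
Reagents that add atoms: tetrabromomethane, BrC(Br)(Br)Br
Why: Appel bromination of a primary allylic alcohol under neutral conditions that leave the silyl ether intact.

Step 3
Reactants: 3 {[2-(bromomethyl)prop-2-en-1-yl]oxy}(tert-butyl)dimethylsilane; 4 allylmagnesium bromide
Product: 5 tert-butyl(dimethyl)[(2-methylidenehex-5-en-1-yl)oxy]silane
Conditions: CuI (10 mol %), THF, −30 → 0 °C
Reagents that add atoms: none
Why: Copper-catalysed allyl–allyl coupling in which the SN2 and SN2' pathways converge on the same 1,5-diene, giving C1–C4 and C15 in one piece.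

Step 4
Reactants: 5 tert-butyl(dimethyl)[(2-methylidenehex-5-en-1-yl)oxy]silane; 6 (E)-but-2-enal
Product: 7 (2E)-6-({[tert-butyl(dimethyl)silyl]oxy}methyl)hepta-2,6-dienal
Conditions: second-generation Hoveyda–Grubbs catalyst, (H2IMes)Cl2Ru(=CH-C6H4-2-O-i-Pr) (3 mol %), 6 (5 equiv), CH2Cl2, 40 °C
Reagents that add atoms: none
Why: Olefin cross-metathesis in which only the monosubstituted alkene reacts (the 1,1-disubstituted alkene is a spectator) and the conjugated enal forms E-selectively.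

Step 5
Reactants: 7 (2E)-6-({[tert-butyl(dimethyl)silyl]oxy}methyl)hepta-2,6-dienal
Product: 8 (2Z)-6-({[tert-butyl(dimethyl)silyl]oxy}methyl)-2-iodohepta-2,6-dienal
Conditions: I2, K2CO3, DMAP (20 mol %), THF/H2O 1:1, rt
Reagents that add atoms: iodine, II
Why: Baylis–Hillman-type α-iodination (amine conjugate addition, enolate iodination, elimination) gives the thermodynamically preferred Z iodo-enal with the chain cis to iodine and trans to CHO, which is the C1=C10 geometry of the target.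

Step 6
Reactants: 8 (2Z)-6-({[tert-butyl(dimethyl)silyl]oxy}methyl)-2-iodohepta-2,6-dienal
Product: 9 tert-butyl{[(5Z)-6-iodo-7,7-dimethoxy-2-methylidenehept-5-en-1-yl]oxy}dimethylsilane
Conditions: MeOSiMe3 (3 equiv), TMSOTf (5 mol %), CH2Cl2, −78 °C; pyridine quench
Reagents that add atoms: methoxytrimethylsilane, CO[Si](C)(C)C
Why: Noyori aprotic acetalisation masks C14 as a dimethyl acetal without touching the TBS ether or the alkene geometry.

Step 7
Reactants: 10 (2S)-but-3-ene-1,2-diol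
Product: 11 (4S)-4-ethenyl-2-(4-methoxyphenyl)-1,3-dioxolane (mixture of C2 epimers)
Conditions: 4-MeOC6H4CH(OMe)2, PPTS (cat.), CH2Cl2, rt
Reagents that add atoms: 1-(dimethoxymethyl)-4-methoxybenzene, COc1ccc(C(OC)OC)cc1
Why: Acid-catalysed transacetalisation of the 1,2-diol; the C8 stereocentre comes from the chiral pool and is not touched.

Step 8
Reactants: 11 (4S)-4-ethenyl-2-(4-methoxyphenyl)-1,3-dioxolane
Product: 12 (2S)-2-[(4-methoxyphenyl)methoxy]but-3-en-1-ol
Conditions: i-Bu2AlH (3 equiv), CH2Cl2, −78 → 0 °C; aq. potassium sodium tartrate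
Reagents that add atoms: none
Why: Regioselective reductive acetal opening in which aluminium coordinates the less hindered primary oxygen, leaving the PMB group on the secondary (C8) oxygen and the primary alcohol free.

Step 9
Reactants: 12 (2S)-2-[(4-methoxyphenyl)methoxy]but-3-en-1-ol; 13 2-(bromomethyl)prop-2-enoic acid
Product: 14 (2S)-2-[(4-methoxyphenyl)methoxy]but-3-en-1-yl 2-(bromomethyl)prop-2-enoate
Conditions: DCC, DMAP (5 mol %), CH2Cl2, 0 °C → rt
Reagents that add atoms: none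
Why: Steglich esterification of the only free hydroxyl, bringing in C11–C13 with the allylic bromide already in place.

Step 10
Reactants: 14 (2S)-2-[(4-methoxyphenyl)methoxy]but-3-en-1-yl 2-(bromomethyl)prop-2-enoate
Product: 15 (5S)-3-(bromomethyl)-5-[(4-methoxyphenyl)methoxy]-5,6-dihydro-2H-pyran-2-one
Conditions: second-generation Hoveyda–Grubbs catalyst (5 mol %), toluene (5 mM), 80 °C
Reagents that add atoms: none
Why: Ring-closing metathesis of a 2-substituted acrylate with the allylic-ether vinyl group gives the six-membered unsaturated lactone, which locks C8 trans to the CH2Br terminus across C7=C11.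

Step 11
Reactants: 15 (5S)-3-(bromomethyl)-5-[(4-methoxyphenyl)methoxy]-5,6-dihydro-2H-pyran-2-one; 16 prop-2-enal
Product: 19 (4S,5R)-5-ethenyl-4-{(1S)-2-hydroxy-1-[(4-methoxyphenyl)methoxy]ethyl}-3-methylideneoxolan-2-one, via allylzinc bromide 17 (not isolated), via δ-lactone Barbier adduct 18 (not isolated)
Conditions: Zn dust, 16 (3 equiv), THF/sat. aq. NH4Cl, 0 °C → rt; then crude, CSA (10 mol %), CH2Cl2, rt
Reagents that add atoms: none
Why: Zinc Barbier allylation through a closed chair transition state in which the ring-enforced E-type allylzinc gives the anti relationship between the C6 hydroxyl and C8, acrolein adds to C7 on the face opposite the adjacent C8 OPMB group, and acid-promoted δ→γ translactonisation of the C6 hydroxyl then delivers the trans α-methylene-γ-butyrolactone (6R,7S) and frees the primary C9 alcohol.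

Step 12
Reactants: 19 (4S,5R)-5-ethenyl-4-{(1S)-2-hydroxy-1-[(4-methoxyphenyl)methoxy]ethyl}-3-methylideneoxolan-2-one
Product: 20 (2S)-2-[(2R,3S)-2-ethenyl-4-methylidene-5-oxooxolan-3-yl]-2-[(4-methoxyphenyl)methoxy]acetaldehyde
Conditions: Dess–Martin periodinane, pyridine, CH2Cl2, 0 °C → rt; used crude
Reagents that add atoms: none
Why: Buffered Dess–Martin oxidation of the primary alcohol gives the α-alkoxy aldehyde without epimerising C8 or touching the Michael-acceptor lactone.

Step 13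
Reactants: 9 tert-butyl{[(5Z)-6-iodo-7,7-dimethoxy-2-methylidenehept-5-en-1-yl]oxy}dimethylsilane; 20 (2S)-2-[(2R,3S)-2-ethenyl-4-methylidene-5-oxooxolan-3-yl]-2-[(4-methoxyphenyl)methoxy]acetaldehyde
Product: 23 (4S,5R)-4-[(1S,2S,3E)-7-({[tert-butyl(dimethyl)silyl]oxy}methyl)-3-(dimethoxymethyl)-2-hydroxy-1-[(4-methoxyphenyl)methoxy]octa-3,7-dien-1-yl]-5-ethenyl-3-methylideneoxolan-2-one, via alkenyllithium 21 (not isolated), via alkenylmagnesium bromide 22 (not isolated)
Conditions: 9 (1.3 equiv), t-BuLi (2.6 equiv), Et2O, −78 °C; MgBr2·OEt2; then 20 precomplexed with MgBr2·OEt2 in CH2Cl2, −78 °C; aq. NH4Cl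
Reagents that add atoms: none
Why: Cram-chelate 1,2-addition in which iodine–lithium exchange and transmetalation retain the alkene geometry, magnesium bridges the aldehyde and α-OPMB oxygens, and the alkenyl group attacks anti to C7 to give the 8,9-syn (threo) alcohol, that is 9S, while the lactone is left alone at −78 °C.

Step 14
Reactants: 23 (4S,5R)-4-[(1S,2S,3E)-7-({[tert-butyl(dimethyl)silyl]oxy}methyl)-3-(dimethoxymethyl)-2-hydroxy-1-[(4-methoxyphenyl)methoxy]octa-3,7-dien-1-yl]-5-ethenyl-3-methylideneoxolan-2-one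
Product: 24 (4R,5R)-4-[(1S,2S,3E)-7-({[tert-butyl(dimethyl)silyl]oxy}methyl)-3-(dimethoxymethyl)-1,2-dihydroxyocta-3,7-dien-1-yl]-5-ethenyl-3-methylideneoxolan-2-one
Conditions: DDQ, CH2Cl2/pH 7 phosphate buffer 10:1, 0 °C; used crude
Reagents that add atoms: none
Why: Oxidative PMB cleavage under wet buffered conditions, where water intercepts the oxocarbenium ion ahead of the neighbouring C9 hydroxyl, frees the C8 hydroxyl while the acetal, silyl ether and stereocentres are unchanged (the C7 descriptor changes only through CIP priorities).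

Step 15
Reactants: 24 (4R,5R)-4-[(1S,2S,3E)-7-({[tert-butyl(dimethyl)silyl]oxy}methyl)-3-(dimethoxymethyl)-1,2-dihydroxyocta-3,7-dien-1-yl]-5-ethenyl-3-methylideneoxolan-2-one; 25 (2Z)-2-methylbut-2-enoic acid (angelic acid)
Product: 27 (1S,2S,3E)-7-({[tert-butyl(dimethyl)silyl]oxy}methyl)-3-(dimethoxymethyl)-1-[(2R,3S)-2-ethenyl-4-methylidene-5-oxooxolan-3-yl]octa-3,7-diene-1,2-diyl bis[(2Z)-2-methylbut-2-enoate], via angelic 2,4,6-trichlorobenzoic anhydride 26 (not isolated)
Conditions: 25 (6 equiv), 2,4,6-Cl3C6H2COCl, Et3N, toluene, rt; then 24, 80 °C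
Reagents that add atoms: none
Why: Yamaguchi-type mixed-anhydride esterification of both secondary hydroxyls without DMAP, which avoids Z→E isomerisation of the angelate to tiglate and leaves all stereocentres untouched.

Step 16
Reactants: 27 (1S,2S,3E)-7-({[tert-butyl(dimethyl)silyl]oxy}methyl)-3-(dimethoxymethyl)-1-[(2R,3S)-2-ethenyl-4-methylidene-5-oxooxolan-3-yl]octa-3,7-diene-1,2-diyl bis[(2Z)-2-methylbut-2-enoate]
Product: 28 (3aS,4S,5S,6E,10E,11aR)-10-({[tert-butyl(dimethyl)silyl]oxy}methyl)-6-(dimethoxymethyl)-3-methylidene-2-oxo-2,3,3a,4,5,8,9,11a-octahydrocyclodeca[b]furan-4,5-diyl bis[(2Z)-2-methylbut-2-enoate]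
Conditions: second-generation Hoveyda–Grubbs catalyst (20 mol %, in portions), toluene (0.5 mM), 100 °C
Reagents that add atoms: none
Why: Ring-closing metathesis between the C5 vinyl group and the C4 1,1-disubstituted alkene closes the ten-membered ring, and the new trisubstituted C4=C5 alkene is expected ring-cis (C6 cis to C3) because a cis,cis-cyclodeca-1,5-diene is the least strained arrangement, while the electron-poor exo-methylene and angelate alkenes stay inert.

Step 17
Reactants: 28 (3aS,4S,5S,6E,10E,11aR)-10-({[tert-butyl(dimethyl)silyl]oxy}methyl)-6-(dimethoxymethyl)-3-methylidene-2-oxo-2,3,3a,4,5,8,9,11a-octahydrocyclodeca[b]furan-4,5-diyl bis[(2Z)-2-methylbut-2-enoate]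
Product: 29 (3aS,4S,5S,6E,10E,11aR)-6-formyl-10-(hydroxymethyl)-3-methylidene-2-oxo-2,3,3a,4,5,8,9,11a-octahydrocyclodeca[b]furan-4,5-diyl bis[(2Z)-2-methylbut-2-enoate]
Conditions: aq. HF (48%)/MeCN 1:19, 0 °C → rt
Reagents that add atoms: water, O
Why: Mild aqueous acid hydrolyses the allylic dimethyl acetal to the enal and cleaves the primary TBS ether in the same operation, leaving the angelates, the α-methylene lactone and all four stereocentres untouched.

## Compound list

1 | 2-methylidenepropane-1,3-diol | C=C(CO)CO | starting material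
2 | 2-({[tert-butyl(dimethyl)silyl]oxy}methyl)prop-2-en-1-ol | C=C(CO)CO[Si](C)(C)C(C)(C)C | intermediate
3 | {[2-(bromomethyl)prop-2-en-1-yl]oxy}(tert-butyl)dimethylsilane | C=C(CBr)CO[Si](C)(C)C(C)(C)C | intermediate
4 | allylmagnesium bromide | C=CC[Mg]Br | starting material
5 | tert-butyl(dimethyl)[(2-methylidenehex-5-en-1-yl)oxy]silane | C=CCCC(=C)CO[Si](C)(C)C(C)(C)C | intermediate
6 | (E)-but-2-enal (crotonaldehyde) | C/C=C/C=O | starting material
7 | (2E)-6-({[tert-butyl(dimethyl)silyl]oxy}methyl)hepta-2,6-dienal | O=C/C=C/CCC(=C)CO[Si](C)(C)C(C)(C)C | intermediate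
8 | (2Z)-6-({[tert-butyl(dimethyl)silyl]oxy}methyl)-2-iodohepta-2,6-dienal | O=C/C(I)=C/CCC(=C)CO[Si](C)(C)C(C)(C)C | intermediate
9 | tert-butyl{[(5Z)-6-iodo-7,7-dimethoxy-2-methylidenehept-5-en-1-yl]oxy}dimethylsilane | COC(OC)/C(I)=C/CCC(=C)CO[Si](C)(C)C(C)(C)C | intermediate
10 | (2S)-but-3-ene-1,2-diol | C=C[C@@H](CO)O | starting material
11 | (4S)-4-ethenyl-2-(4-methoxyphenyl)-1,3-dioxolane (C2 epimers) | C=C[C@H]1COC(c2ccc(OC)cc2)O1 | intermediate
12 | (2S)-2-[(4-methoxyphenyl)methoxy]but-3-en-1-ol | C=C[C@@H](CO)OCc1ccc(OC)cc1 | intermediate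
13 | 2-(bromomethyl)prop-2-enoic acid | C=C(CBr)C(=O)O | starting material
14 | (2S)-2-[(4-methoxyphenyl)methoxy]but-3-en-1-yl 2-(bromomethyl)prop-2-enoate | C=C[C@@H](COC(=O)C(=C)CBr)OCc1ccc(OC)cc1 | intermediate
15 | (5S)-3-(bromomethyl)-5-[(4-methoxyphenyl)methoxy]-5,6-dihydro-2H-pyran-2-one | BrCC1=C[C@H](OCc2ccc(OC)cc2)COC1=O | intermediate
16 | prop-2-enal (acrolein) | C=CC=O | starting material
17 | bromo({(5S)-5-[(4-methoxyphenyl)methoxy]-2-oxo-5,6-dihydro-2H-pyran-3-yl}methyl)zinc | Br[Zn]CC1=C[C@H](OCc2ccc(OC)cc2)COC1=O | intermediate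
18 | (4S,5S)-4-[(1R)-1-hydroxyprop-2-en-1-yl]-5-[(4-methoxyphenyl)methoxy]-3-methylideneoxan-2-one | C=C1C(=O)OC[C@@H](OCc2ccc(OC)cc2)[C@@H]1[C@H](O)C=C | intermediate
19 | (4S,5R)-5-ethenyl-4-{(1S)-2-hydroxy-1-[(4-methoxyphenyl)methoxy]ethyl}-3-methylideneoxolan-2-one | C=C1C(=O)O[C@H](C=C)[C@H]1[C@H](OCc2ccc(OC)cc2)CO | intermediate
20 | (2S)-2-[(2R,3S)-2-ethenyl-4-methylidene-5-oxooxolan-3-yl]-2-[(4-methoxyphenyl)methoxy]acetaldehyde | C=C1C(=O)O[C@H](C=C)[C@H]1[C@H](OCc2ccc(OC)cc2)C=O | intermediate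
21 | [(2E)-7-({[tert-butyl(dimethyl)silyl]oxy}methyl)-1,1-dimethoxyocta-2,7-dien-2-yl]lithium | COC(OC)/C([Li])=C/CCC(=C)CO[Si](C)(C)C(C)(C)C | intermediate
22 | [(2Z)-7-({[tert-butyl(dimethyl)silyl]oxy}methyl)-1,1-dimethoxyocta-2,7-dien-2-yl]magnesium bromide | COC(OC)/C([Mg]Br)=C/CCC(=C)CO[Si](C)(C)C(C)(C)C | intermediate
23 | (4S,5R)-4-[(1S,2S,3E)-7-({[tert-butyl(dimethyl)silyl]oxy}methyl)-3-(dimethoxymethyl)-2-hydroxy-1-[(4-methoxyphenyl)methoxy]octa-3,7-dien-1-yl]-5-ethenyl-3-methylideneoxolan-2-one | C=C1C(=O)O[C@H](C=C)[C@H]1[C@H](OCc2ccc(OC)cc2)[C@@H](O)/C(C(OC)OC)=C\CCC(=C)CO[Si](C)(C)C(C)(C)C | intermediate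
24 | (4R,5R)-4-[(1S,2S,3E)-7-({[tert-butyl(dimethyl)silyl]oxy}methyl)-3-(dimethoxymethyl)-1,2-dihydroxyocta-3,7-dien-1-yl]-5-ethenyl-3-methylideneoxolan-2-one | C=C1C(=O)O[C@H](C=C)[C@H]1[C@H](O)[C@@H](O)/C(C(OC)OC)=C\CCC(=C)CO[Si](C)(C)C(C)(C)C | intermediate
25 | (2Z)-2-methylbut-2-enoic acid (angelic acid) | C/C=C(/C)C(=O)O | starting material
26 | (2Z)-2-methylbut-2-enoic 2,4,6-trichlorobenzoic anhydride | C/C=C(/C)C(=O)OC(=O)c1c(Cl)cc(Cl)cc1Cl | intermediate
27 | (1S,2S,3E)-7-({[tert-butyl(dimethyl)silyl]oxy}methyl)-3-(dimethoxymethyl)-1-[(2R,3S)-2-ethenyl-4-methylidene-5-oxooxolan-3-yl]octa-3,7-diene-1,2-diyl bis[(2Z)-2-methylbut-2-enoate] | C=C1C(=O)O[C@H](C=C)[C@H]1[C@H](OC(=O)/C(C)=C\C)[C@@H](OC(=O)/C(C)=C\C)/C(C(OC)OC)=C\CCC(=C)CO[Si](C)(C)C(C)(C)C | intermediate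
28 | (3aS,4S,5S,6E,10E,11aR)-10-({[tert-butyl(dimethyl)silyl]oxy}methyl)-6-(dimethoxymethyl)-3-methylidene-2-oxo-2,3,3a,4,5,8,9,11a-octahydrocyclodeca[b]furan-4,5-diyl bis[(2Z)-2-methylbut-2-enoate] | C=C1C(=O)O[C@@H]2/C=C(/CO[Si](C)(C)C(C)(C)C)CC/C=C(/C(OC)OC)[C@H](OC(=O)/C(C)=C\C)[C@@H](OC(=O)/C(C)=C\C)[C@@H]12 | intermediate
29 | (3aS,4S,5S,6E,10E,11aR)-6-formyl-10-(hydroxymethyl)-3-methylidene-2-oxo-2,3,3a,4,5,8,9,11a-octahydrocyclodeca[b]furan-4,5-diyl bis[(2Z)-2-methylbut-2-enoate] (CNP0139154.1) | C=C1C(=O)O[C@@H]2/C=C(/CO)CC/C=C(/C=O)[C@H](OC(=O)/C(C)=C\C)[C@@H](OC(=O)/C(C)=C\C)[C@@H]12 | target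

## Summary

Total step count: 17 (steps 1–6 for iodide 9, steps 7–12 for aldehyde 20, steps 13–17 after the union).
Longest linear sequence: 11 steps (steps 1–6 then 13–17, or equally steps 7–12 then 13–17).

Three steps most likely to fail, each with one fallback:

Step 11 (Barbier allylation and translactonisation). The allylzinc 17 carries the C8 alkoxide in a position where 1,4-elimination to a pyranone can compete, and the facial and anti selectivity rest on analogy to bromomethyl-butenolide chemistry. The fallback replaces the transient organozinc with an isolable allylboron reagent. It sets out from bromide 15: Pd2(dba)3-catalysed borylation with bis(pinacolato)diboron in toluene gives the allylboronate (5S)-5-[(4-methoxyphenyl)methoxy]-3-[(4,4,5,5-tetramethyl-1,3,2-dioxaborolan-2-yl)methyl]-5,6-dihydro-2H-pyran-2-one F1. This reagent cannot β-eliminate and adds to acrolein 16 (toluene, 80 °C, or Sc(OTf)3 catalysis at low temperature) through a tight Zimmerman–Traxler chair with the same anti, trans-to-OPMB outcome. Aqueous work-up gives adduct 18, and the same CSA translactonisation brings the route back at 19.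

Step 13 (chelation-controlled fragment union). The alkenyl Grignard 22 may attack the α-methylene lactone, or chelation control may be incomplete. The fallback sets out from iodide 9 and aldehyde 20 and changes both the carbon–carbon bond-forming method and the source of the C9 configuration. Nozaki–Hiyama–Kishi coupling (CrCl2, NiCl2 1 mol %, DMSO, rt), which tolerates the lactone, gives the allylic alcohols as a C9 mixture, mainly the Felkin product (4S,5R)-4-[(1S,2R,3E)-7-({[tert-butyl(dimethyl)silyl]oxy}methyl)-3-(dimethoxymethyl)-2-hydroxy-1-[(4-methoxyphenyl)methoxy]octa-3,7-dien-1-yl]-5-ethenyl-3-methylideneoxolan-2-one F2. Dess–Martin oxidation of the mixture gives the enone (4S,5R)-4-[(1S,3Z)-7-({[tert-butyl(dimethyl)silyl]oxy}methyl)-3-(dimethoxymethyl)-1-[(4-methoxyphenyl)methoxy]-2-oxoocta-3,7-dien-1-yl]-5-ethenyl-3-methylideneoxolan-2-one F3. Reduction with (S)-2-methyl-CBS-oxazaborolidine and catecholborane (toluene, −78 °C), with reagent control reinforcing non-chelated Felkin–Anh hydride delivery, gives the 9S alcohol, and the route is rejoined at 23.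

Step 16 (ten-membered ring-closing metathesis). The hindered 1,1-disubstituted alkene, ring strain and the two bulky angelates next to the reacting chain may stall the closure or favour oligomers. The fallback sets out from alcohol 23 and closes the ring before the diol is unmasked and esterified, so the metathesis substrate is far less encumbered and the esters are put on the ring afterwards. Metathesis of 23 (same catalyst, toluene, 0.5 mM, 100 °C) gives the macrocycle (3aS,4S,5S,6E,10E,11aR)-10-({[tert-butyl(dimethyl)silyl]oxy}methyl)-6-(dimethoxymethyl)-5-hydroxy-4-[(4-methoxyphenyl)methoxy]-3-methylidene-3a,4,5,8,9,11a-hexahydrocyclodeca[b]furan-2(3H)-one F4. Buffered DDQ gives the macrocyclic diol (3aR,4S,5S,6E,10E,11aR)-10-({[tert-butyl(dimethyl)silyl]oxy}methyl)-6-(dimethoxymethyl)-4,5-dihydroxy-3-methylidene-3a,4,5,8,9,11a-hexahydrocyclodeca[b]furan-2(3H)-one F5. Bis-angeloylation with 25 through anhydride 26 (toluene, 80 °C) then returns to the route at 28.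

Further compounds

F1 | step 11 | (5S)-5-[(4-methoxyphenyl)methoxy]-3-[(4,4,5,5-tetramethyl-1,3,2-dioxaborolan-2-yl)methyl]-5,6-dihydro-2H-pyran-2-one | CC1(C)OB(CC2=C[C@H](OCc3ccc(OC)cc3)COC2=O)OC1(C)C
F2 | step 13 | (4S,5R)-4-[(1S,2R,3E)-7-({[tert-butyl(dimethyl)silyl]oxy}methyl)-3-(dimethoxymethyl)-2-hydroxy-1-[(4-methoxyphenyl)methoxy]octa-3,7-dien-1-yl]-5-ethenyl-3-methylideneoxolan-2-one | C=C1C(=O)O[C@H](C=C)[C@H]1[C@H](OCc2ccc(OC)cc2)[C@H](O)/C(C(OC)OC)=C\CCC(=C)CO[Si](C)(C)C(C)(C)C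
F3 | step 13 | (4S,5R)-4-[(1S,3Z)-7-({[tert-butyl(dimethyl)silyl]oxy}methyl)-3-(dimethoxymethyl)-1-[(4-methoxyphenyl)methoxy]-2-oxoocta-3,7-dien-1-yl]-5-ethenyl-3-methylideneoxolan-2-one | C=C1C(=O)O[C@H](C=C)[C@H]1[C@H](OCc2ccc(OC)cc2)C(=O)/C(C(OC)OC)=C\CCC(=C)CO[Si](C)(C)C(C)(C)C
F4 | step 16 | (3aS,4S,5S,6E,10E,11aR)-10-({[tert-butyl(dimethyl)silyl]oxy}methyl)-6-(dimethoxymethyl)-5-hydroxy-4-[(4-methoxyphenyl)methoxy]-3-methylidene-3a,4,5,8,9,11a-hexahydrocyclodeca[b]furan-2(3H)-one | C=C1C(=O)O[C@@H]2/C=C(/CO[Si](C)(C)C(C)(C)C)CC/C=C(/C(OC)OC)[C@H](O)[C@@H](OCc3ccc(OC)cc3)[C@@H]12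
F5 | step 16 | (3aR,4S,5S,6E,10E,11aR)-10-({[tert-butyl(dimethyl)silyl]oxy}methyl)-6-(dimethoxymethyl)-4,5-dihydroxy-3-methylidene-3a,4,5,8,9,11a-hexahydrocyclodeca[b]furan-2(3H)-one | C=C1C(=O)O[C@@H]2/C=C(/CO[Si](C)(C)C(C)(C)C)CC/C=C(/C(OC)OC)[C@H](O)[C@@H](O)[C@@H]12
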